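## Retrosynthetic overview

1. Target 23 ⇐ aldehyde 22 by Wittig methylenation of the CHO on the quaternary carbon.
2. 22 ⇐ 2-methylidenecyclohexanol 21 by a semipinacol ring contraction (C6 shifts from C1 to C2), triggered by Co–H hydrogen-atom transfer and radical–polar crossover. This is the key step and the proposed new transformation; it makes the cyclopentane and the quaternary centre.
3. 21 ⇐ ketone 18 (α'-hydroxylation, methylenation); 18 ⇐ 2-alkenyl enone 13 + (Z)-alkenyl iodide 2 by Cu-catalysed asymmetric conjugate addition, then C2 equilibration to trans.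
4. 13 ⇐ alkyne 10 + 2-iodocyclohexenone 11 (carboalumination / Negishi coupling); 10 ⇐ (R)-3-bromo-2-methylpropanol 3 by two Cu-catalysed Grignard couplings; 2 ⇐ 4-methylpentanal 1 (iodo-Wittig).
5. Rings: the only ring is bought as a six-membered enone (11) and contracted to the cyclopentane in step 9.

Abbreviations used in names: RZ = (2Z)-6-methylhept-2-en-2-yl; RE = (1E,6S)-2,6,10-trimethylundec-1-en-1-yl.

Assumption: the phosphoramidite antipode named in step 6 is the one that gives the 3S adduct (sense taken from related Cu-catalysed additions to cyclohexenones); if a test run shows the opposite sense, the enantiomeric ligand is used.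

## Route

Step 1
Reactants: 1 4-methylpentanal
Product: 2 (2Z)-2-iodo-6-methylhept-2-ene
Conditions: EtPPh3I, n-BuLi, THF, 0 °C; I2, −78 °C; NaHMDS, −20 °C; then 1, −78 °C → rt
Reagents that add atoms: ethyltriphenylphosphonium iodide CC[P+](c1ccccc1)(c1ccccc1)c1ccccc1.[I-]; iodine II
Why: Stork–Zhao-type iodo-Wittig olefination, in which the non-stabilised α-iodo ylide reacts under kinetic control and places iodine cis to the alkyl chain, so the Z iodide is the main isomer.

Step 2
Reactants: 3 (2R)-3-bromo-2-methylpropan-1-ol; 4 3-methylbutylmagnesium bromide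
Product: 5 (2S)-2,6-dimethylheptan-1-ol
Conditions: 4 (2.4 equiv), Li2CuCl4 (3 mol%), THF, −40 °C → rt; H2O
Reagents that add atoms: none
Why: Kochi-type Cu-catalysed sp3–sp3 Grignard coupling at the primary bromide (the first equivalent of 4 only deprotonates OH); the stereocentre is not at the reacting carbon and is carried through (R→S is only a change of CIP priorities).

Step 3
Reactants: 5 (2S)-2,6-dimethylheptan-1-ol
Product: 6 (2S)-2,6-dimethylheptyl 4-methylbenzenesulfonate
Conditions: TsCl, pyridine, CH2Cl2, 0 °C → rt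
Reagents that add atoms: 4-methylbenzenesulfonyl chloride Cc1ccc(cc1)S(=O)(=O)Cl
Why: O-sulfonylation of the primary alcohol, which leaves the stereocentre untouched.

Step 4
Reactants: 6 (2S)-2,6-dimethylheptyl 4-methylbenzenesulfonate; 7 (4-bromobut-1-yn-1-yl)trimethylsilane (4-bromobut-1-yne in its C-silyl-protected form)
Product: 10 (6S)-6,10-dimethylundec-1-yne, via Grignard reagent 8 (not isolated), via silylalkyne 9 (not isolated)
Conditions: 7, Mg, THF, rt; 6, Li2CuCl4 (5 mol%), THF, −20 °C → rt; then MeOH, K2CO3, rt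
Reagents that add atoms: none
Why: A second Kochi-type Cu-catalysed coupling (primary tosylate + primary alkylmagnesium) followed by base-catalysed methanolysis of the C–Si bond in the same pot; the stereocentre is again not involved.

Step 5
Reactants: 10 (6S)-6,10-dimethylundec-1-yne; 11 2-iodocyclohex-2-en-1-one
Product: 13 2-RE-cyclohex-2-en-1-one, via alkenylalane 12 (not isolated)
Conditions: Me3Al (2 equiv), Cp2ZrCl2 (20 mol%), CH2Cl2, 0 °C → rt; evaporate excess Me3Al; 11, Pd(PPh3)4 (5 mol%), ZnCl2 (20 mol%), THF, rt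
Reagents that add atoms: trimethylaluminium C[Al](C)C
Why: Negishi Zr-catalysed syn-carboalumination (Me to C2, Al to C1) fixes the E trisubstituted alkene, and the alkenylalane then cross-couples with the α-iodoenone with retention (Negishi coupling).

Step 6
Reactants: 2 (2Z)-2-iodo-6-methylhept-2-ene; 13 2-RE-cyclohex-2-en-1-one
Product: 18 (2R,3S)-3-RZ-2-RE-cyclohexan-1-one, via alkenyllithium 14 (not isolated), via alkenylalane 15 (not isolated), via aluminium enolate 16 (not isolated), via cis ketone 17 (not isolated)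
Conditions: 2, t-BuLi (2 equiv), Et2O, −78 °C; Me2AlCl, −78 → −30 °C; 13, CuTC (10 mol%), (S,R,R)-BINOL/bis(1-phenylethyl)amine phosphoramidite (11 mol%), Et2O/THF, −30 °C; H2O; DBU (cat.), CH2Cl2, rt
Reagents that add atoms: none
Why: Cu-catalysed asymmetric conjugate addition of an alkenylalane (I/Li and Li/Al exchange retain the Z geometry, and alkenyl transfers in preference to methyl) sets C3 under ligand control, and base equilibration of the epimerisable C2 gives the trans-diequatorial ketone.

Step 7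
Reactants: 18 (2R,3S)-3-RZ-2-RE-cyclohexan-1-one
Product: 20 (2R,3S,6R)-6-hydroxy-3-RZ-2-RE-cyclohexan-1-one, via lithium enolate 19 (not isolated)
Conditions: LDA, THF, −78 °C; 3-phenyl-2-(phenylsulfonyl)oxaziridine, −78 °C; H2O
Reagents that add atoms: 3-phenyl-2-(phenylsulfonyl)oxaziridine O=S(=O)(c1ccccc1)N1OC1c1ccccc1
Why: Davis enolate oxidation, in which kinetic deprotonation occurs at the unhindered C6 methylene rather than the tertiary C2–H, the oxaziridine spares the three C=C bonds, and axial attack gives the 2,6-trans (axial OH) epimer as the main product.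

Step 8
Reactants: 20 (2R,3S,6R)-6-hydroxy-3-RZ-2-RE-cyclohexan-1-one
Product: 21 (1R,3R,4S)-2-methylidene-4-RZ-3-RE-cyclohexan-1-ol
Conditions: Ph3PCH3Br (3 equiv), KOtBu (2.9 equiv), THF, 0 → 50 °C; H2O
Reagents that add atoms: methyltriphenylphosphonium bromide C[P+](c1ccccc1)(c1ccccc1)c1ccccc1.[Br-]
Why: Wittig methylenation with excess ylide, which tolerates the free hydroxyl as its alkoxide, and any C2 epimerisation returns the trans isomer.

Step 9
Reactants: 21 (1R,3R,4S)-2-methylidene-4-RZ-3-RE-cyclohexan-1-ol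
Product: 22 (1R,2R,3S)-1-methyl-3-RZ-2-RE-cyclopentane-1-carbaldehyde
Conditions: Co(II)(salen) (5 mol%), N-fluoro-2,4,6-trimethylpyridinium triflate (1.2 equiv), PhSiH3 (1.1 equiv), acetone, 0 °C
Reagents that add atoms: none
Why: Proposed new method: Co(III)–H (from silane and the N–F oxidant) transfers H• to the 1,1-disubstituted exocyclic alkene faster than to the two trisubstituted alkenes, the tertiary C2 radical is oxidised (radical–polar crossover, alkyl-Co(IV)/cation), and the C1–C6 ring bond shifts to C2 with the hydroxyl lone pair pushing (semipinacol 1,2-shift), contracting the ring and forming the aldehyde; in the chair with both alkenyl groups equatorial, C6 bonds to C2 on the face that leaves the new CH3 cis and the CHO trans to the neighbouring RE group, and the axial C1–OH keeps C1–H out of alignment for hydride shift; the closest known reaction type is the HAT/radical–polar-crossover semipinacol ring expansion or 1,2-aryl shift of tertiary allylic alcohols (and the Lewis-acid ring contraction of 1-methylcyclohexene oxide), not yet shown as a ring contraction of a secondary 2-methylidenecycloalkanol.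

Step 10
Reactants: 22 (1R,2R,3S)-1-methyl-3-RZ-2-RE-cyclopentane-1-carbaldehyde
Product: 23 (1S,2R,3S)-1-ethenyl-1-methyl-3-RZ-2-RE-cyclopentane
Conditions: Ph3PCH3Br (2 equiv), KOtBu (1.9 equiv), THF, 0 °C → rt
Reagents that add atoms: methyltriphenylphosphonium bromide C[P+](c1ccccc1)(c1ccccc1)c1ccccc1.[Br-]
Why: Wittig methylenation of an aldehyde with no α-hydrogen, so nothing can epimerise or enolise.

## Compound list

1 | 4-methylpentanal | CC(C)CCC=O | starting material
2 | (2Z)-2-iodo-6-methylhept-2-ene | I/C(C)=C\CCC(C)C | intermediate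
3 | (2R)-3-bromo-2-methylpropan-1-ol | OC[C@@H](C)CBr | starting material
4 | 3-methylbutylmagnesium bromide | CC(C)CC[Mg]Br | starting material
5 | (2S)-2,6-dimethylheptan-1-ol | OC[C@@H](C)CCCC(C)C | intermediate
6 | (2S)-2,6-dimethylheptyl 4-methylbenzenesulfonate | Cc1ccc(cc1)S(=O)(=O)OC[C@@H](C)CCCC(C)C | intermediate
7 | (4-bromobut-1-yn-1-yl)trimethylsilane | C[Si](C)(C)C#CCCBr | starting material
8 | [4-(trimethylsilyl)but-3-yn-1-yl]magnesium bromide | C[Si](C)(C)C#CCC[Mg]Br | intermediate (not isolated)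
9 | trimethyl[(6S)-6,10-dimethylundec-1-yn-1-yl]silane | C[Si](C)(C)C#CCCC[C@@H](C)CCCC(C)C | intermediate (not isolated)
10 | (6S)-6,10-dimethylundec-1-yne | C#CCCC[C@@H](C)CCCC(C)C | intermediate
11 | 2-iodocyclohex-2-en-1-one | O=C1CCCC=C1I | starting material
12 | dimethyl[(1E,6S)-2,6,10-trimethylundec-1-en-1-yl]alumane | C[Al](C)/C=C(\C)CCC[C@@H](C)CCCC(C)C | intermediate (not isolated)
13 | 2-[(1E,6S)-2,6,10-trimethylundec-1-en-1-yl]cyclohex-2-en-1-one | O=C1CCCC=C1/C=C(\C)CCC[C@@H](C)CCCC(C)C | intermediate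
14 | (6-methylhept-2-en-2-yl)lithium, Li cis to the C4 chain (geometry of 2 retained) | [Li]/C(C)=C\CCC(C)C | intermediate (not isolated)
15 | dimethyl[(2Z)-6-methylhept-2-en-2-yl]alumane | C[Al](C)/C(C)=C\CCC(C)C | intermediate (not isolated)
16 | dimethylaluminium enolate of 18 (O–Al on C1, C1=C2; 3R by CIP, same spatial arrangement as in 18) | C[Al](C)OC1=C(/C=C(\C)CCC[C@@H](C)CCCC(C)C)[C@@H](/C(C)=C\CCC(C)C)CCC1 | intermediate (not isolated)
17 | (2S,3S)-3-RZ-2-RE-cyclohexan-1-one (cis C2 epimer of 18) | O=C1CCC[C@H](/C(C)=C\CCC(C)C)[C@@H]1/C=C(\C)CCC[C@@H](C)CCCC(C)C | intermediate (not isolated)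
18 | (2R,3S)-3-RZ-2-RE-cyclohexan-1-one (alkenyl groups trans) | O=C1CCC[C@H](/C(C)=C\CCC(C)C)[C@H]1/C=C(\C)CCC[C@@H](C)CCCC(C)C | intermediate
19 | lithium (5S,6R)-5-RZ-6-RE-cyclohex-1-en-1-olate | [Li]OC1=CCC[C@H](/C(C)=C\CCC(C)C)[C@H]1/C=C(\C)CCC[C@@H](C)CCCC(C)C | intermediate (not isolated)
20 | (2R,3S,6R)-6-hydroxy-3-RZ-2-RE-cyclohexan-1-one (OH trans to RE) | O=C1[C@H](O)CC[C@H](/C(C)=C\CCC(C)C)[C@H]1/C=C(\C)CCC[C@@H](C)CCCC(C)C | intermediate
21 | (1R,3R,4S)-2-methylidene-4-RZ-3-RE-cyclohexan-1-ol | C=C1[C@H](O)CC[C@H](/C(C)=C\CCC(C)C)[C@H]1/C=C(\C)CCC[C@@H](C)CCCC(C)C | intermediate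
22 | (1R,2R,3S)-1-methyl-3-RZ-2-RE-cyclopentane-1-carbaldehyde (CH3 cis, CHO trans to RE) | O=C[C@]1(C)CC[C@H](/C(C)=C\CCC(C)C)[C@H]1/C=C(\C)CCC[C@@H](C)CCCC(C)C | intermediate
23 | (1S,2R,3S)-1-ethenyl-1-methyl-3-[(2Z)-6-methylhept-2-en-2-yl]-2-[(1E,6S)-2,6,10-trimethylundec-1-en-1-yl]cyclopentane | C=C[C@]1(C)CC[C@H](/C(C)=C\CCC(C)C)[C@H]1/C=C(\C)CCC[C@@H](C)CCCC(C)C | target

## Step count and risks

Total step count: 10. Longest linear sequence: 9 (steps 2–10; step 1 is a one-step branch that joins at step 6).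

The three steps most likely to fail:

**Step 9 (the proposed ring contraction).** Possible failure modes are a 1,2-hydride shift from C1 or from the allylic C3–H instead of the C6 shift, HAT to the trisubstituted alkenes, isomerisation of the allylic alcohol to the 2-methyl ketone, and a conformer other than the diequatorial chair delivering the C1 epimer. The fallback uses known chemistry, sets out from 21 and comes back at 23. Hydroxyl-directed epoxidation (VO(acac)2, t-BuOOH, CH2Cl2, 0 °C), which touches only the alkene next to OH and delivers oxygen syn to it, gives the spiro-epoxy alcohol F1. A Lewis-acid 2,3-epoxy-alcohol semipinacol rearrangement (BF3·OEt2, CH2Cl2, −78 °C; the tertiary C–O bond opens and C6 migrates anti to it) gives the ring-contracted hydroxymethyl aldehyde F2. Wittig methylenation gives the vinyl alcohol F3, TsCl/pyridine gives the neopentyl tosylate F4, and LiEt3BH (THF, reflux) reduces it to the methyl group of 23.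

**Step 6 (asymmetric conjugate addition to an α-alkenyl enone).** The acceptor is less reactive and less precedented than the parent enone, the ee is uncertain, and the β,γ-unsaturated ketone may drift into conjugation during equilibration. The fallback sets out from 2 (as alane 15) and from 10 (as alane 12) and comes back at 18. Alane 15 is added under the same Cu/phosphoramidite catalysis to cyclohex-2-en-1-one F5, the best-precedented acceptor, to give the aluminium enolate F6. Ac2O traps it as the enol acetate F7, and MeLi (2 equiv, THF, 0 °C) releases the regiodefined lithium enolate F8. Pd-catalysed α-alkenylation (Pd(dba)2/Q-Phos, THF, rt) with the alkenyl iodide F9, made by iodinolysis (I2, THF, −30 °C) of alane 12, followed by the DBU equilibration gives 18.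

**Step 8 (methylenation of a hindered, enolisable α-hydroxy ketone).** The reaction may be slow, the α-ketol may isomerise, or the alkene may move into conjugation under basic ylide conditions. The fallback sets out from 20 and comes back at 21. Non-basic 1,2-addition of (trimethylsilyl)methyllithium/CeCl3 (3 equiv, THF, −78 °C) gives the β-hydroxysilane F10, and Peterson elimination (KH, THF, 0 °C → rt) gives 21.

## Further compounds

F1 | step 9 | (3R,4R,7S,8R)-7-RZ-8-RE-1-oxaspiro[2.5]octan-4-ol (epoxide O syn to OH, both trans to RE) | O1C[C@]12[C@H](O)CC[C@H](/C(C)=C\CCC(C)C)[C@H]2/C=C(\C)CCC[C@@H](C)CCCC(C)C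
F2 | step 9 | (1R,2R,3S)-1-(hydroxymethyl)-3-RZ-2-RE-cyclopentane-1-carbaldehyde | O=C[C@]1(CO)CC[C@H](/C(C)=C\CCC(C)C)[C@H]1/C=C(\C)CCC[C@@H](C)CCCC(C)C
F3 | step 9 | [(1R,2R,3S)-1-ethenyl-3-RZ-2-RE-cyclopentyl]methanol | C=C[C@]1(CO)CC[C@H](/C(C)=C\CCC(C)C)[C@H]1/C=C(\C)CCC[C@@H](C)CCCC(C)C
F4 | step 9 | [(1R,2R,3S)-1-ethenyl-3-RZ-2-RE-cyclopentyl]methyl 4-methylbenzenesulfonate | C=C[C@]1(COS(=O)(=O)c2ccc(C)cc2)CC[C@H](/C(C)=C\CCC(C)C)[C@H]1/C=C(\C)CCC[C@@H](C)CCCC(C)C
F5 | step 6 | cyclohex-2-en-1-one | O=C1CCCC=C1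
F6 | step 6 | dimethyl{[(3S)-3-RZ-cyclohex-1-en-1-yl]oxy}alumane | C[Al](C)OC1=C[C@@H](/C(C)=C\CCC(C)C)CCC1
F7 | step 6 | (3S)-3-RZ-cyclohex-1-en-1-yl acetate | CC(=O)OC1=C[C@@H](/C(C)=C\CCC(C)C)CCC1
F8 | step 6 | lithium (3S)-3-RZ-cyclohex-1-en-1-olate | [Li]OC1=C[C@@H](/C(C)=C\CCC(C)C)CCC1
F9 | step 6 | (1E,6S)-1-iodo-2,6,10-trimethylundec-1-ene | I/C=C(\C)CCC[C@@H](C)CCCC(C)C
F10 | step 8 | (2R,5S,6R)-5-RZ-6-RE-1-[(trimethylsilyl)methyl]cyclohexane-1,2-diol (C1 epimers) | C[Si](C)(C)CC1(O)[C@H](O)CC[C@H](/C(C)=C\CCC(C)C)[C@H]1/C=C(\C)CCC[C@@H](C)CCCC(C)C
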